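Numbering (daucane): ring A = C1 (quaternary, CH3)–C2–C3–C4 (OH, iPr)–C5 (H). Ring B = C1–C5–C6 (O-anisoyl)–C7=C8 (CH3)–C9 (=O)–C10 (OH). β is the face of the C1 methyl.
Feature used: in ring B the acyloin C9(=O)–C10H(OH) sits between quaternary C1 and the C7=C8 alkene. It is read as the product of an α-ketol shift of C1 from C9 to a formyl carbon C10 carried by a cyclohexene (C1, C5, C6, C7, C8, C9), so the six-membered ring becomes ring B in the last step.
The 9-hydroxy-9-formyl group comes from a 9-methylidene trans-hydrindene by dihydroxylation and oxidation. Its cyclohexene is closed at C7=C8 by ring-closing metathesis.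
All stereocentres descend from one catalytic step. Enantioselective conjugate addition of a 2-isoprenyl alane (C8, C9, C10, C8-CH3) to 3-methylcyclopent-2-enone makes quaternary C1, acrolein traps the enolate (C6, C7), and an isopropyl nucleophile then adds to C4.
Order of rings: ring A (bought) → cyclohexene (metathesis) → ring B (ring expansion).

Key step: step 7

Remark: the enantiomer of the imidazolinium ligand in step 1 is taken to be the one that delivers (S)-configured C1. Daucane numbers are used for all intermediates.

Step 1
Reactants: 1 2-methylbut-1-en-3-yne; 2 3-methylcyclopent-2-en-1-one; 3 acrolein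
Product: 6 (2S,3S)-2-[(1S)-1-hydroxyprop-2-en-1-yl]-3-methyl-3-(3-methylbuta-1,3-dien-2-yl)cyclopentan-1-one, via dienylalane 4 (not isolated), via aluminium enolate 5 (not isolated)
Conditions: 1, iBu2AlH, Ni(dppp)Cl2 (3 mol %), THF, 22 °C; then 2, CuCl2·2H2O (5 mol %), enantiopure sulfonate-bearing imidazolinium salt (5 mol %), −30 °C; then 3, −78 °C; aq. potassium sodium tartrate
Reagents that add atoms: none
Why: Nickel-catalysed α-selective hydroalumination puts aluminium on the internal alkyne carbon, the copper/N-heterocyclic-carbene-catalysed enantioselective conjugate addition of the alkenylalane (ligand control) builds quaternary C1 as (S), and the regiodefined aluminium (E)-enolate adds to acrolein through a closed Zimmerman–Traxler transition state on the face opposite the bulky dienyl group, which sets C5 trans to it and C6 as the anti aldol.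

Step 2
Reactants: 6 aldol adduct
Product: 7 (2S,3S)-3-methyl-3-(3-methylbuta-1,3-dien-2-yl)-2-[(1S)-1-(triethylsilyloxy)prop-2-en-1-yl]cyclopentan-1-one
Conditions: Et3SiCl, imidazole, DMF, 0 °C
Reagents that add atoms: chlorotriethylsilane CC[Si](Cl)(CC)CC
Why: Standard silylation of the secondary allylic alcohol under near-neutral conditions blocks retro-aldol cleavage and dehydration in the next step and creates no stereocentre.

Step 3
Reactants: 7 silyl ether ketone; 8 isopropylmagnesium chloride
Product: 10 (1R,2S,3S)-2-[(1S)-1-hydroxyprop-2-en-1-yl]-3-methyl-3-(3-methylbuta-1,3-dien-2-yl)-1-(propan-2-yl)cyclopentan-1-ol, via silyl ether carbinol 9 (not isolated)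
Conditions: CeCl3 (anhydrous), THF, −78 °C; then 1 M HCl, THF, 0 °C
Reagents that add atoms: none
Why: The CeCl3-promoted Grignard 1,2-addition suppresses enolisation and β-hydride reduction of the hindered cyclopentanone, the nucleophile enters from the α face opposite the neighbouring C5 side chain so that the C4 hydroxyl is β (4R), and the acidic work-up cleaves the labile triethylsilyl ether.

Step 4
Reactants: 10 diol; 11 4-methoxybenzoyl chloride
Product: 12 (1S)-1-[(1S,2R,5S)-2-hydroxy-5-methyl-5-(3-methylbuta-1,3-dien-2-yl)-2-(propan-2-yl)cyclopentyl]prop-2-en-1-yl 4-methoxybenzoate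
Conditions: Et3N, DMAP (cat.), CH2Cl2, 0 °C to rt
Reagents that add atoms: none
Why: DMAP-catalysed acylation distinguishes the secondary allylic C6 hydroxyl from the unreactive tertiary C4 hydroxyl and proceeds with retention at C6.

Step 5
Reactants: 12 tetraene ester
Product: 13 (3R,3aS,4S,7aS)-3-hydroxy-6,7a-dimethyl-7-methylidene-3-(propan-2-yl)-2,3,3a,4,7,7a-hexahydro-1H-inden-4-yl 4-methoxybenzoate
Conditions: second-generation Hoveyda–Grubbs catalyst (5 mol %), toluene (2 mM), 80 °C
Reagents that add atoms: none
Why: Ring-closing metathesis starts at the monosubstituted vinyl group and closes onto the isopropenyl terminus of the diene to give the trisubstituted C7=C8 alkene of a trans-hydrindene, because closure onto the other 1,1-disubstituted alkene would give a highly strained trans-bicyclo[3.3.0]octene.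

Step 6
Reactants: 13 methylidene diene
Product: 14 (3R,3aS,4S,7R,7aS)-3,7-dihydroxy-7-(hydroxymethyl)-6,7a-dimethyl-3-(propan-2-yl)-2,3,3a,4,7,7a-hexahydro-1H-inden-4-yl 4-methoxybenzoate
Conditions: OsO4 (3 mol %), N-methylmorpholine N-oxide, acetone/H2O, 0 °C
Reagents that add atoms: N-methylmorpholine N-oxide C[N+]1([O-])CCOCC1; water O
Why: Upjohn dihydroxylation should pick the sterically open exocyclic methylidene over the trisubstituted ring alkene, which is deactivated by the allylic ester and shielded on both faces, and OsO4 approaches from the α face opposite the axial angular methyl on adjacent C1, which sets C9 (hydroxyl α, hydroxymethyl β).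

Step 7
Reactants: 14 triol
Product: 16 (3R,3aS,4S,8R,8aS)-3,8-dihydroxy-6,8a-dimethyl-7-oxo-3-(propan-2-yl)-1,2,3,3a,4,7,8,8a-octahydroazulen-4-yl 4-methoxybenzoate (CNP0299970.1), via hydroxy aldehyde 15 (not isolated)
Conditions: SO3·pyridine, DMSO, Et3N, CH2Cl2, 0 °C; then DBU (0.3 equiv), rt
Reagents that add atoms: none
Why: Parikh–Doering oxidation touches only the primary C10 hydroxyl (those at C4 and C9 are tertiary) and gives the non-enolisable α-hydroxy aldehyde 15, after which DBU starts an α-ketol (acyloin) rearrangement in which the C9 alkoxide pushes the C9–C1 σ-bond onto the formyl carbon C10, so that C10 is inserted between C9 and C1 and the cyclohexene becomes the cycloheptenone. The closest known reaction type is the base-induced D-homoannulation of 17-hydroxy-17-acyl steroids, where a carbinol next to an angular-methyl quaternary carbon also enlarges its ring by one atom. No new ring is closed: the existing six-membered ring is enlarged by a suprafacial 1,2-shift in which C1 migrates with retention. The only new stereocentre, C10, is controlled by the C9 configuration from step 6: with a non-chelating amidinium counter-ion the two C–O dipoles stand antiperiplanar, C1 attacks the aldehyde face turned towards it and the hydroxyl ends up β (10R), which should also be the pseudo-equatorial, hydrogen-bonded and therefore preferred position if C10 equilibrates. The step needs C1 and not the vinylic C8 to migrate: the shift is reversible, only C1 migration turns the aldehyde into a ketone conjugated with C7=C8 and relieves the clash of the adjacent fully substituted C9 and C1, and a leak through C8 migration would reach the same acyloin by enediol tautomerism. The anisoate, the tertiary C4 hydroxyl and the C7=C8 alkene are inert to the amine bases used.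

Compound list
1 | 2-methylbut-1-en-3-yne | C#CC(C)=C | starting material
2 | 3-methylcyclopent-2-en-1-one | CC1=CC(=O)CC1 | starting material
3 | acrolein (prop-2-enal) | C=CC=O | starting material
4 | diisobutyl(3-methylbuta-1,3-dien-2-yl)aluminium | C=C(C)C(=C)[Al](CC(C)C)CC(C)C | intermediate
5 | diisobutylaluminium C4=C5 enolate of (S)-3-methyl-3-(3-methylbuta-1,3-dien-2-yl)cyclopentanone | C=C(C)C(=C)[C@@]1(C)CCC(O[Al](CC(C)C)CC(C)C)=C1 | intermediate
6 | (2S,3S)-2-[(1S)-1-hydroxyprop-2-en-1-yl]-3-methyl-3-(3-methylbuta-1,3-dien-2-yl)cyclopentan-1-one | C=C[C@H](O)[C@H]1C(=O)CC[C@]1(C)C(=C)C(C)=C | intermediate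
7 | (2S,3S)-3-methyl-3-(3-methylbuta-1,3-dien-2-yl)-2-[(1S)-1-(triethylsilyloxy)prop-2-en-1-yl]cyclopentan-1-one | C=C[C@H](O[Si](CC)(CC)CC)[C@H]1C(=O)CC[C@]1(C)C(=C)C(C)=C | intermediate
8 | isopropylmagnesium chloride | CC(C)[Mg]Cl | starting material
9 | (1R,2S,3S)-3-methyl-3-(3-methylbuta-1,3-dien-2-yl)-1-(propan-2-yl)-2-[(1S)-1-(triethylsilyloxy)prop-2-en-1-yl]cyclopentan-1-ol | C=C[C@H](O[Si](CC)(CC)CC)[C@H]1[C@](O)(C(C)C)CC[C@]1(C)C(=C)C(C)=C | intermediate
10 | (1R,2S,3S)-2-[(1S)-1-hydroxyprop-2-en-1-yl]-3-methyl-3-(3-methylbuta-1,3-dien-2-yl)-1-(propan-2-yl)cyclopentan-1-ol | C=C[C@H](O)[C@H]1[C@](O)(C(C)C)CC[C@]1(C)C(=C)C(C)=C | intermediate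
11 | 4-methoxybenzoyl chloride | COc1ccc(cc1)C(Cl)=O | starting material
12 | (1S)-1-[(1S,2R,5S)-2-hydroxy-5-methyl-5-(3-methylbuta-1,3-dien-2-yl)-2-(propan-2-yl)cyclopentyl]prop-2-en-1-yl 4-methoxybenzoate | C=C[C@H](OC(=O)c1ccc(OC)cc1)[C@H]1[C@](O)(C(C)C)CC[C@]1(C)C(=C)C(C)=C | intermediate
13 | trans-hydrindene diene: 1β-methyl, 4β-hydroxy, 5α-H, 6α-anisoyloxy, C7=C8, 9-methylidene | COc1ccc(C(=O)O[C@H]2C=C(C)C(=C)[C@@]3(C)CC[C@@](O)(C(C)C)[C@H]23)cc1 | intermediate
14 | triol: as 13 but with 9α-hydroxy and 9β-hydroxymethyl | COc1ccc(C(=O)O[C@H]2C=C(C)[C@](O)(CO)[C@@]3(C)CC[C@@](O)(C(C)C)[C@H]23)cc1 | intermediate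
15 | α-hydroxy aldehyde: as 14 but with 9β-formyl | COc1ccc(C(=O)O[C@H]2C=C(C)[C@](O)(C=O)[C@@]3(C)CC[C@@](O)(C(C)C)[C@H]23)cc1 | intermediate
16 | CNP0299970.1, 6α-(4-methoxybenzoyloxy)-4β,10β-dihydroxydauc-7-en-9-one | COc1ccc(C(=O)O[C@H]2C=C(C)C(=O)[C@H](O)[C@@]3(C)CC[C@@](O)(C(C)C)[C@H]23)cc1 | target

Total step count: 7. Longest linear sequence: 7 steps (from 1 or 2 to 16).

Steps most likely to fail

Step 7 (key step). What may go wrong is migration of the vinylic C8 in place of C1, loss of configuration at C10 by enolisation, or base-induced drift of the acyloin through its enediol to other tautomers. The fallback leaves the anionic manifold for a Lewis-acid semipinacol shift on a silyl ether.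
- It sets out from 14, which is oxidised with IBX in DMSO without base so that 15 can be isolated.
- Me3SiOTf and 2,6-lutidine convert both tertiary hydroxyls into the bis(trimethylsilyl) ether F1.
- The bulky, non-chelating methylaluminium bis(4-bromo-2,6-di-tert-butylphenoxide) in CH2Cl2 at low temperature activates only the formyl oxygen. C1 shifts to C10 with the dipoles antiperiplanar, and the silyl group moves from O9 to O10 to give the α-silyloxy ketone F2, in a medium free of base.
- HF·pyridine removes both silyl groups and the route is rejoined at 16.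

Step 3. What may go wrong is enolisation or β-hydride reduction of the crowded ketone in place of addition, or poor facial selectivity. The fallback builds the isopropyl carbinol from two small nucleophiles.
- It sets out from 7. Diphenylsulfonium ethylide (from ethyldiphenylsulfonium tetrafluoroborate and t-BuLi, THF, −78 °C) adds from the α face and closes to the spiro-epoxide F3. Its oxygen is β, and the configuration at the methyl-bearing epoxide carbon is irrelevant.
- Me2CuLi, assisted by BF3·OEt2 if needed, opens the epoxide at its CH(CH3) carbon. This completes the isopropyl group and rejoins the route at 9.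

Step 1. What may go wrong is sluggish or unselective capture of the aluminium enolate by acrolein, consumption of the aldehyde by excess alane, or erosion of the anti selectivity. The fallback decouples bond formation at C1 from that at C5–C6.
- It sets out from 5, which is quenched with acetic anhydride to the isolable, regiodefined enol acetate F4.
- MeLi (2 equiv, THF, 0 °C) releases the lithium enolate F5 free of aluminium species.
- Addition of acrolein at −78 °C through the closed transition state rejoins the route at 6.

Further compounds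
F1 | step 7 | bis(trimethylsilyl) ether of 15 (O4 and O9 silylated) | COc1ccc(C(=O)O[C@H]2C=C(C)[C@](O[Si](C)(C)C)(C=O)[C@@]3(C)CC[C@@](O[Si](C)(C)C)(C(C)C)[C@H]23)cc1
F2 | step 7 | 4,10-bis(trimethylsilyl) ether of 16 | COc1ccc(C(=O)O[C@H]2C=C(C)C(=O)[C@H](O[Si](C)(C)C)[C@@]3(C)CC[C@@](O[Si](C)(C)C)(C(C)C)[C@H]23)cc1
F3 | step 3 | spiro-epoxide of 7 at C4 (oxygen β, methyl-bearing carbon undefined) | C=C[C@H](O[Si](CC)(CC)CC)[C@H]1[C@@]2(OC2C)CC[C@]1(C)C(=C)C(C)=C
F4 | step 1 | (S)-3-methyl-3-(3-methylbuta-1,3-dien-2-yl)cyclopent-1-en-1-yl acetate | C=C(C)C(=C)[C@@]1(C)CCC(OC(C)=O)=C1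
F5 | step 1 | lithium (S)-3-methyl-3-(3-methylbuta-1,3-dien-2-yl)cyclopent-1-en-1-olate | C=C(C)C(=C)[C@@]1(C)CCC(O[Li])=C1
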